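The 3 questions are one question put at 3 times: how much target stands against isomer of the product in a flask whose concentration lies between those of the elm and oak runs.

| flask | substrate | other conformer | free catalyst | remark | time |
|---|---|---|---|---|---|
| elm | 0.25 M | 1 equiv | 0.8 mol% | run made earlier |  |
| oak | 1 M | 1 equiv | 0.8 mol% | run made earlier |  |
| flask | 0.50 M | 1.00 equiv | 0.8 mol% |  | 2.5 min |

| run | time / min | target / % | isomer of the product / % | substrate / % |
|---|---|---|---|---|
| elm | 0.250 | 4.8 | 65.2 | 3.2 |
| elm | 0.833 | 6.2 | 91.2 | 0 |
| elm | 1.33 | 6.4 | 93.7 | 0.1 |
| elm | 2.00 | 7.0 | 92.8 | 0 |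
| elm | 3.00 | 7.0 | 94.1 | 0.5 |
| oak | 0.250 | 6.0 | 92.7 | 0.2 |
| oak | 0.833 | 6.6 | 92.8 | 0.2 |
| oak | 1.33 | 6.8 | 94.2 | 1.0 |
| oak | 2.00 | 7.3 | 92.6 | 0 |
| oak | 3.00 | 6.9 | 91.9 | 0.5 |

(readings scatter by 0.5 percentage points)

* ratio of target to isomer of the product at 0.20 s
* ratio of target to isomer of the product at 5.0 s
* ratio of target to isomer of the product at 2.5 min

- the numbers in the tables scatter by 0.5 percentage points (one standard deviation)

From the readings from 1.33 min onward, in both runs, I reckon:

target summed ÷ isomer summed = 0.0740

I call this the product ratio, the amount of target made per amount of isomer of the product made.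

Oak has a substrate concentration 4.00 times that of elm, yet the same late readings give 0.0727 in elm and 0.0753 in oak. Elm also reads 0.0736 at 0.250 min, with isomer of the product still at 65.2 %.

A flat ratio suggests a simple picture. Suppose the catalyst turns one common feed into target at rate a × catalyst × feed, and into isomer of the product at rate b × catalyst × feed. Integrating from the start gives:

target = a × ∫ catalyst × feed dt
isomer = b × ∫ catalyst × feed dt
target ÷ isomer = a ÷ b

The same integral stands in both lines, so it cancels, however catalyst and feed change with time. I therefore commit to 0.0740 at each of the asked times in the flask.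

The forecast gives 0.07, 0.07 and 0.074, with the remark “Concentration has no clear effect”. My value stands a little above its two early values.

The flask gives 0.0722, 0.0722 and 0.0722.

    free catalyst + other conformer → free catalyst + isomer of the product (k = 43.0 M⁻¹ s⁻¹)
    substrate + free catalyst → free catalyst + target (k = 27.0 M⁻¹ s⁻¹)
    substrate ⇌ other conformer, settled at all times (K = 8.70)
    substrate + free catalyst → spent catalyst (k = 0.140 M⁻¹ s⁻¹)

The largest single effect on the flask's ratio is the balance kept between substrate and other conformer, both ways: without it the ratio at 2.5 min is 0.994, not 0.0722. In the flask at 0.0750 min, the product ratio times 48.1 % of isomer of the product gives 3.56 % of target, and the flask holds 3.47 %. In the neighbour charged with 2.50 equiv of other conformer, the product ratio times 93.2 % of isomer of the product gives 6.90 % of target, and at 2.50 min that neighbour holds 6.73 %.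

The data are simulated with made-up constants, and the scatter is random.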